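**Assumption:** the target has no stereocentre and no stereogenic double bond, so there is no enantiomer to select; the route delivers the single achiral compound.

**Retrosynthetic overview**
1. No ring is formed; the benzene ring is bought intact and the target 10 comes from global O-debenzylation of 9.
2. Key disconnection: the aryl C(sp2)–CH2(sp3) bond, made by Ni-catalysed reductive cross-electrophile coupling of aryl bromide 4 with alkyl bromide 7, which already carries the stearate ester. The usual last-step esterification of the free phenolic propanol is avoided.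
3. 4 comes from benzylation of 5-bromo-3-methoxycatechol 3, which comes from Dakin oxidation of commercial 5-bromo-o-vanillin 1 (CHO as a masked OH fixes the 3,4-dihydroxy-5-methoxy pattern).
4. 7 comes from 3-bromopropan-1-ol 5 and octadecanoyl chloride 6.

**Route**

Step 1
Reactants: 1 5-bromo-2-hydroxy-3-methoxybenzaldehyde
Product: 3 5-bromo-3-methoxybenzene-1,2-diol, via aryl formate 2 (not isolated)
Conditions: 30% H2O2 (1.2 equiv), 2 M NaOH (1.0 equiv), H2O/THF, 0 °C to rt, N2; then 1 M HCl to pH 2
Reagents that add atoms: hydrogen peroxide, OO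
Why: Dakin oxidation; the electron-rich o-hydroxyaryl group migrates in the peroxide adduct to give formate 2, which is hydrolysed in the basic medium to the catechol; no stereocentre is formed.

Step 2
Reactants: 3 5-bromo-3-methoxybenzene-1,2-diol
Product: 4 1,2-bis(benzyloxy)-5-bromo-3-methoxybenzene
Conditions: BnBr (2.3 equiv), K2CO3 (3 equiv), degassed DMF, 60 °C, N2
Reagents that add atoms: benzyl bromide, BrCc1ccccc1
Why: Williamson ether synthesis on both phenoxides; it masks the chelating, oxidation-prone catechol for the Ni/Zn step, and the aryl bromide is inert to these conditions.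

Step 3
Reactants: 5 3-bromopropan-1-ol; 6 octadecanoyl chloride (stearoyl chloride)
Product: 7 3-bromopropyl octadecanoate
Conditions: pyridine (1.2 equiv), DMAP (5 mol%), CH2Cl2, 0 °C to rt
Reagents that add atoms: none
Why: nucleophilic acyl substitution (DMAP-catalysed acylation) of a primary alcohol; the primary bromide is untouched at 0 °C to rt.

Step 4
Reactants: 4 1,2-bis(benzyloxy)-5-bromo-3-methoxybenzene; 7 3-bromopropyl octadecanoate (1.25 equiv)
Product: 9 3-[3,4-bis(benzyloxy)-5-methoxyphenyl]propyl octadecanoate, via alkyl iodide 8 (not isolated)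
Conditions: NiI2·xH2O (10 mol%), 4,4'-dimethoxy-2,2'-bipyridine (10 mol%), NaI (25 mol%), pyridine (10 mol%), Zn dust (2 equiv), DMPU, 60 °C, N2
Reagents that add atoms: none
Why: Ni-catalysed reductive cross-electrophile coupling (Weix type). Ni(0) adds oxidatively to the unhindered aryl bromide, while the alkyl halide (bromide 7 in equilibrium with iodide 8 through catalytic NaI) enters as a radical, and Ar–Ni(III)–alkyl reductive elimination forms the C(sp2)–C(sp3) bond. The two activation modes give cross-selectivity, and the ester, benzyl ethers and methyl ether are tolerated; no stereocentre is formed.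

Step 5
Reactants: 9 3-[3,4-bis(benzyloxy)-5-methoxyphenyl]propyl octadecanoate
Product: 10 3-(3,4-dihydroxy-5-methoxyphenyl)propyl octadecanoate
Conditions: H2 (1 atm), 10% Pd/C, EtOAc/EtOH 4:1, rt; filter and concentrate under N2
Reagents that add atoms: none
Why: catalytic hydrogenolysis of the two benzyl aryl ethers under neutral conditions; the alkyl ester, aryl methyl ether and arene are not reduced, and no stereocentre exists to scramble.

**Compound list**
1 | 5-bromo-2-hydroxy-3-methoxybenzaldehyde (5-bromo-o-vanillin) | O=Cc1cc(Br)cc(OC)c1O | starting material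
2 | 5-bromo-2-hydroxy-3-methoxyphenyl formate (aryl formate) | O=COc1cc(Br)cc(OC)c1O | intermediate
3 | 5-bromo-3-methoxybenzene-1,2-diol | Oc1cc(Br)cc(OC)c1O | intermediate
4 | 1,2-bis(benzyloxy)-5-bromo-3-methoxybenzene | COc1cc(Br)cc(OCc2ccccc2)c1OCc1ccccc1 | intermediate
5 | 3-bromopropan-1-ol | OCCCBr | starting material
6 | octadecanoyl chloride (stearoyl chloride) | CCCCCCCCCCCCCCCCCC(Cl)=O | starting material
7 | 3-bromopropyl octadecanoate | CCCCCCCCCCCCCCCCCC(=O)OCCCBr | intermediate
8 | 3-iodopropyl octadecanoate (alkyl iodide) | CCCCCCCCCCCCCCCCCC(=O)OCCCI | intermediate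
9 | 3-[3,4-bis(benzyloxy)-5-methoxyphenyl]propyl octadecanoate | CCCCCCCCCCCCCCCCCC(=O)OCCCc1cc(OC)c(OCc2ccccc2)c(OCc2ccccc2)c1 | intermediate
10 | 3-(3,4-dihydroxy-5-methoxyphenyl)propyl octadecanoate | CCCCCCCCCCCCCCCCCC(=O)OCCCc1cc(O)c(O)c(OC)c1 | target

**Step count**
Total steps: 5. Longest linear sequence: 4 steps (1 → 3 → 4 → 9 → 10); step 3 is a one-step side branch.

**Three steps most likely to fail, with fallbacks**

Step 4 (cross-electrophile coupling) is the riskiest. Alkyl homodimer, biaryl or hydrodehalogenation could erode the yield with this electron-rich aryl bromide. The fallback replaces the reductive coupling with a B-alkyl Suzuki–Miyaura coupling and sets out from 6 and 4. Octadecanoyl chloride 6 is acylated onto allyl alcohol (pyridine, DMAP cat., CH2Cl2) to give allyl octadecanoate F1. Anti-Markovnikov hydroboration with 9-BBN-H (THF, 0 °C to rt) gives 3-(9-borabicyclo[3.3.1]nonan-9-yl)propyl octadecanoate F2. This is coupled in the same pot with aryl bromide 4 (Pd(dppf)Cl2 5 mol%, aq. K3PO4, THF/DMF, 60 °C), and the route is rejoined at 9.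

Step 1 (Dakin oxidation) is second. The free bromocatechol 3 can be over-oxidised to the o-quinone in alkaline peroxide. The fallback never exposes a free catechol; it sets out from 1 and comes back at 4. Compound 1 is O-benzylated (BnBr, K2CO3, DMF) to 2-(benzyloxy)-5-bromo-3-methoxybenzaldehyde F3. Baeyer–Villiger oxidation with mCPBA (CH2Cl2, rt) gives 2-(benzyloxy)-5-bromo-3-methoxyphenyl formate F4. Methanolysis (K2CO3 cat., MeOH, rt) gives 2-(benzyloxy)-5-bromo-3-methoxyphenol F5, and a second benzylation (BnBr, K2CO3, DMF) gives 4.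

Step 5 (hydrogenolysis) is third. Debenzylation of the flanked central ether may stall, or the waxy product may oxidise or adsorb on the catalyst. The fallback changes the protecting-group strategy to a non-reductive unmasking; it sets out from 3 and comes back at 10. Catechol 3 is silylated (TBSCl, imidazole, DMF) to 1,2-bis(tert-butyldimethylsilyloxy)-5-bromo-3-methoxybenzene F6. The same Ni/Zn cross-electrophile coupling with 7 gives 3-[3,4-bis(tert-butyldimethylsilyloxy)-5-methoxyphenyl]propyl octadecanoate F7. Desilylation with Et3N·3HF (THF, rt) leaves the ester intact and gives 10.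

**Further compounds**
F1 | step 4 | allyl octadecanoate | CCCCCCCCCCCCCCCCCC(=O)OCC=C
F2 | step 4 | 3-(9-borabicyclo[3.3.1]nonan-9-yl)propyl octadecanoate | CCCCCCCCCCCCCCCCCC(=O)OCCCB1C2CCCC1CCC2
F3 | step 1 | 2-(benzyloxy)-5-bromo-3-methoxybenzaldehyde | O=Cc1cc(Br)cc(OC)c1OCc1ccccc1
F4 | step 1 | 2-(benzyloxy)-5-bromo-3-methoxyphenyl formate | O=COc1cc(Br)cc(OC)c1OCc1ccccc1
F5 | step 1 | 2-(benzyloxy)-5-bromo-3-methoxyphenol | Oc1cc(Br)cc(OC)c1OCc1ccccc1
F6 | step 5 | 1,2-bis(tert-butyldimethylsilyloxy)-5-bromo-3-methoxybenzene | COc1cc(Br)cc(O[Si](C)(C)C(C)(C)C)c1O[Si](C)(C)C(C)(C)C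
F7 | step 5 | 3-[3,4-bis(tert-butyldimethylsilyloxy)-5-methoxyphenyl]propyl octadecanoate | CCCCCCCCCCCCCCCCCC(=O)OCCCc1cc(OC)c(O[Si](C)(C)C(C)(C)C)c(O[Si](C)(C)C(C)(C)C)c1
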